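**Assumption (chemistry):** the target 15 has no stereocentre and exists as rapidly equilibrating enol tautomers; every filicinic-type ring is drawn in the tautomer of the target SMILES.

## Retrosynthetic overview

1. Target 15 is ring A (2-butanoyl-4,4-dimethyl enolised cyclohexanetrione), aromatic ring B (butanoylphloroglucinol) and ring C (the 2-acetyl analogue of ring A), linked A–CH2–B–CH2–C. The last bond made joins the CH2 on C6 of ring A to C5 of ring B, by dehydrogenative (oxidative) coupling of the C-methyl triketone 7 with dimer 13.
2. Enabling feature: in 7 the C6 methyl group sits on the central carbon of the enolised β-diketone unit O=C1–C6(CH3)=C5–OH of ring A, so loss of the enol hydrogen and one methyl hydrogen gives the exocyclic C6=CH2 enetrione 14, an ortho-quinone-methide-like acceptor. In 13 the only unsubstituted carbon of ring B (C5, between C4–OH and C6–OH) is the only free carbon nucleophile.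
3. Dimer 13 is disconnected at its own CH2–ring B bond into acetylfilicinic acid 10, formaldehyde and phlorobutyrophenone 4 (Knoevenagel/Michael bridging).
4. No ring is constructed. Ring B comes from phloroglucinol 1 (step 1); rings A and C arise by dearomative C-methylation of 4 and of 2,4,6-trihydroxyacetophenone 8 (steps 2 and 3); ring C is bridged to ring B first (step 4) and ring A last (step 5).

Key step: step 5

## Route

Step 1
Reactants: 1 phloroglucinol (anhydrous); 2 butyronitrile
Product: 4 phlorobutyrophenone [1-(2,4,6-trihydroxyphenyl)butan-1-one], via ketiminium chloride 3 (not isolated)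
Conditions: 2 (1.1 equiv), HCl (g), ZnCl2 (cat.), Et2O, 0 °C; then H2O, reflux
Reagents that add atoms: water, O
Why: Hoesch acylation, in which the nitrilium species from 2 and HCl attacks the very electron-rich ring once (the precipitating ketiminium salt 3 is deactivated against a second acylation) and hydrolysis of 3 gives the ketone.

Step 2
Reactants: 4 phlorobutyrophenone
Product: 7 C-methyl triketone [2-butanoyl-3,5-dihydroxy-4,4,6-trimethylcyclohexa-2,5-dien-1-one], via 3-methylphlorobutyrophenone 5 (not isolated), via butyrylfilicinic acid 6 (not isolated)
Conditions: NaOMe (3.1 equiv), MeI (3.1 equiv), MeOH, 0 °C to rt; then 1 M HCl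
Reagents that add atoms: methyl iodide, CI
Why: Dearomative C-methylation of an acylphloroglucinol (SN2 alkylation of the ambident phenolate at carbon), in which the first two methyl groups go to the same ring carbon (through 5 to the filicinic acid stage 6) and the third to the remaining nucleophilic ring carbon, as in the known one-flask conversion of acylphloroglucinols into their 4,4,6-trimethyl triketones, while a fourth methylation is held back by the limited amount of MeI.

Step 3
Reactants: 8 2,4,6-trihydroxyacetophenone
Product: 10 acetylfilicinic acid [2-acetyl-3,5-dihydroxy-4,4-dimethylcyclohexa-2,5-dien-1-one], via 3-methylphloracetophenone 9 (not isolated)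
Conditions: NaOMe (2.1 equiv), MeI (2.0 equiv), MeOH, 0 °C to rt; then 1 M HCl
Reagents that add atoms: methyl iodide, CI
Why: The same dearomative C-methylation, stopped with two equivalents of MeI at the gem-dimethyl stage because the delocalised vinylogous-acid anion of 10 is much less nucleophilic than the aromatic phenolates that precede it.

Step 4
Reactants: 10 acetylfilicinic acid; 4 phlorobutyrophenone
Product: 13 norflavaspidic acid AB [2-acetyl-6-[(3-butanoyl-2,4,6-trihydroxyphenyl)methyl]-3,5-dihydroxy-4,4-dimethylcyclohexa-2,5-dien-1-one], via hydroxymethyl adduct 11 (not isolated), via enetrione 12 (not isolated)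
Conditions: 4 (3 equiv), 37% aq. HCHO (1.0 equiv, slow addition), 1% aq. KOH, 0 °C to rt; then 1 M HCl
Reagents that add atoms: formaldehyde, C=O
Why: Knoevenagel condensation followed by Michael (Friedel–Crafts-type) addition, the classical formaldehyde bridging of an acylfilicinic acid to an acylphloroglucinol: the enolate of 10 adds to formaldehyde, 11 loses water to enetrione 12, and 12 is captured at a free ring carbon of the phenolate of 4, which is used in excess to keep down the homodimer of 10 and double bridging of 4.

Step 5
Reactants: 7 C-methyl triketone; 13 norflavaspidic acid AB
Product: 15 target (filixic acid ABB), via enetrione 14 (not isolated)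
Conditions: 13 (1.0 equiv), 7 (1.3 equiv), TEMPO (0.2 equiv), Ag2O (1.3 equiv, in portions), THF, 0 °C to rt, Ar, dark
Reagents that add atoms: none
Why: Proposed new method: the acidic enol 7 should form a silver enolate that is oxidised by one electron to the C6-centred tricarbonyl radical; TEMPO takes this radical on (C6–O bond, then loss of TEMPO-H across C6–CH3, or direct abstraction of a methyl hydrogen), so that the C6 methyl group becomes the exocyclic methylene of enetrione 14, and Ag2O returns TEMPO-H to TEMPO. The free carbon C5 of ring B in 13 then adds to the CH2 terminus of 14 in a Michael (Friedel–Crafts-type) addition, and tautomerisation restores aromatic ring B and the enolised ring A of 15. The closest known reaction type is the Ag2O/TEMPO dehydrogenation of 6-methyl dearomatised acylphloroglucinols to such enetriones with capture in hetero-Diels–Alder reactions, joined here to the familiar conjugate addition of acylphloroglucinols to alkylidene triketones, which makes the step a cross-dehydrogenative C(sp3)–H/C(sp2)–H coupling. No ring is closed and no stereocentre is formed. Site selectivity on 13 is secured because ring B has a single free carbon and O-alkylation is reversible while the C-adduct is the thermodynamic product; chemoselective oxidation of the CH3 of 7 over the bridging CH2 groups of 13 and 15 is expected because 7 is the least hindered and most easily metalated enol, whereas the enols next to the bridges are held in hydrogen bonds to the OH groups of ring B, and it is supported by adding Ag2O in portions at 0 °C to a slight excess of 7. Dimerisation of 14 is limited by its low stationary concentration in the presence of the nucleophile.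

## Compound list

1 | phloroglucinol (benzene-1,3,5-triol) | Oc1cc(O)cc(O)c1 | starting material
2 | butyronitrile | CCCC#N | starting material
3 | 1-(2,4,6-trihydroxyphenyl)butan-1-iminium chloride (ketiminium chloride, not isolated) | CCCC(=[NH2+])c1c(O)cc(O)cc1O.[Cl-] | intermediate
4 | phlorobutyrophenone, 1-(2,4,6-trihydroxyphenyl)butan-1-one | CCCC(=O)c1c(O)cc(O)cc1O | intermediate
5 | 3-methylphlorobutyrophenone, 1-(2,4,6-trihydroxy-3-methylphenyl)butan-1-one (not isolated) | CCCC(=O)c1c(O)cc(O)c(C)c1O | intermediate
6 | butyrylfilicinic acid, 2-butanoyl-3,5-dihydroxy-4,4-dimethylcyclohexa-2,5-dien-1-one (not isolated in the main route) | CCCC(=O)C1=C(O)C(C)(C)C(O)=CC1=O | intermediate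
7 | C-methyl triketone, 2-butanoyl-3,5-dihydroxy-4,4,6-trimethylcyclohexa-2,5-dien-1-one | CCCC(=O)C1=C(O)C(C)(C)C(O)=C(C)C1=O | intermediate
8 | 2,4,6-trihydroxyacetophenone | CC(=O)c1c(O)cc(O)cc1O | starting material
9 | 3-methylphloracetophenone, 1-(2,4,6-trihydroxy-3-methylphenyl)ethan-1-one (not isolated) | CC(=O)c1c(O)cc(O)c(C)c1O | intermediate
10 | acetylfilicinic acid, 2-acetyl-3,5-dihydroxy-4,4-dimethylcyclohexa-2,5-dien-1-one | CC(=O)C1=C(O)C(C)(C)C(O)=CC1=O | intermediate
11 | hydroxymethyl adduct, 2-acetyl-3,5-dihydroxy-6-(hydroxymethyl)-4,4-dimethylcyclohexa-2,5-dien-1-one (not isolated) | CC(=O)C1=C(O)C(C)(C)C(O)=C(CO)C1=O | intermediate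
12 | enetrione, 2-acetyl-3-hydroxy-4,4-dimethyl-6-methylidenecyclohex-2-ene-1,5-dione (not isolated) | CC(=O)C1=C(O)C(C)(C)C(=O)C(=C)C1=O | intermediate
13 | norflavaspidic acid AB, 2-acetyl-6-[(3-butanoyl-2,4,6-trihydroxyphenyl)methyl]-3,5-dihydroxy-4,4-dimethylcyclohexa-2,5-dien-1-one | CCCC(=O)c1c(O)cc(O)c(CC2=C(O)C(C)(C)C(O)=C(C(C)=O)C2=O)c1O | intermediate
14 | enetrione, 2-butanoyl-3-hydroxy-4,4-dimethyl-6-methylidenecyclohex-2-ene-1,5-dione (not isolated) | CCCC(=O)C1=C(O)C(C)(C)C(=O)C(=C)C1=O | intermediate
15 | filixic acid ABB: ring B (1-butanoyl-2,4,6-trihydroxybenzene) carrying at C3 a CH2 link to C6 of acetylfilicinic acid (ring C) and at C5 a CH2 link to C6 of butyrylfilicinic acid (ring A) | CCCC(=O)C1=C(O)C(C)(C)C(O)=C(Cc2c(O)c(CC3=C(O)C(C)(C)C(O)=C(C(C)=O)C3=O)c(O)c(C(=O)CCC)c2O)C1=O | target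

## Step count and risks

Total step count: 5. Longest linear sequence: 3 steps (steps 1, 4, 5; the sequences 1, 2, 5 and 3, 4, 5 are equally long).

Steps most likely to fail:

1. Step 5 (proposed new method). What may go wrong: oxidation may continue at the bridging methylene groups of 13 and of the product, or attack the electron-rich ring B; enetrione 14 may condense with itself before it is captured; and the existing bridge of 13 may exchange under the mildly basic silver conditions. Fallback with known chemistry, setting out from 4 and coming back at 15: 4 would be C-methylated with only two equivalents of MeI (NaOMe, MeOH) and butyrylfilicinic acid 6 isolated at that stage. Compound 6 (1.2 equiv), 13 and 37% aqueous formaldehyde in 1% aq. KOH at 0 °C to rt would then be joined by the classical Knoevenagel/Michael bridging, which passes through 6-(hydroxymethyl)butyrylfilicinic acid F1 and the same enetrione 14, now formed without any oxidant, and should give 15 after acidification.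

2. Step 4. What may go wrong: the bridging may turn statistical, with self-coupling of 10 through 12, self-coupling or double bridging of ring B of 4, and base-promoted exchange of the new bridge. Fallback, setting out from 10 and coming back at 13: 10 would be converted by a Mannich reaction with aqueous dimethylamine and formaldehyde (EtOH, rt) into the isolable Mannich base 2-acetyl-6-[(dimethylamino)methyl]-3,5-dihydroxy-4,4-dimethylcyclohexa-2,5-dien-1-one F2. Heating F2 with 4 (3 equiv) in dioxane at 80–100 °C should release dimethylamine and generate enetrione 12 slowly, in the absence of free formaldehyde and of free 10, so that 12 is captured by ring B of 4 to give 13.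

3. Step 2. What may go wrong: the methylation may not stop cleanly at three methyl groups (halting at the stage of 6 or running on to the tetramethyl triketone), and O-methylation may compete. Fallback, setting out from 4 and coming back at 7: 4 would be methylated with two equivalents of MeI only and 6 isolated, the stage at which the alkylation pauses most readily. The third methyl group would then be introduced by organocatalytic reductive alkylation of 6 with aqueous formaldehyde and Hantzsch ester (L-proline cat., CH2Cl2/EtOH, rt): Knoevenagel condensation gives enetrione 14 and transfer hydrogenation of its exocyclic C=C gives 7. Because the C6 methyl group arises by reduction and the ring then has no free nucleophilic carbon, over-alkylation cannot occur. This fallback makes no compound outside the compound list.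

Further compounds
F1 | step 5 | 2-butanoyl-3,5-dihydroxy-6-(hydroxymethyl)-4,4-dimethylcyclohexa-2,5-dien-1-one | CCCC(=O)C1=C(O)C(C)(C)C(O)=C(CO)C1=O
F2 | step 4 | 2-acetyl-6-[(dimethylamino)methyl]-3,5-dihydroxy-4,4-dimethylcyclohexa-2,5-dien-1-one | CC(=O)C1=C(O)C(C)(C)C(O)=C(CN(C)C)C1=O
F0 | step 2 | none | none
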